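**Retrosynthetic overview**

1. The target is cut at the C3–O–C15′ ester: the hindered C3 acid of the vinyl (left) half acylates the primary C15′–OH of the 14′,15′-diol (right) half; three 2-(trimethylsilyl)ethyl esters are removed last.
2. The left-half vinyl group comes from its own 14,15-diol by Corey–Winter deoxygenation; ring C of each half comes from Sharpless epoxidation of a (Z)-allylic alcohol and 6-exo epoxide opening by the tertiary C8–OH with inversion at C13.
3. Key step: C8–OH, C9–H and the C12–C13 bond arise in one pot by cyclic hydroboration of a 9-vinyl diene, palladium-catalysed B-alkyl Suzuki coupling with (Z)-3-iodobut-2-en-1-ol, and oxidation.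
4. The diene comes from vinylation of a tetrasubstituted enol triflate, C8 methylation, and a ring B keto diester made from 2-methylcyclohex-2-en-1-one by enantioselective Mukaiyama–Michael addition and anti alkylation (C5, C10).
5. Ring order: ring B is the bought enone and is decorated first; ring C is closed last in each half; the two halves, built in parallel with different ester patterns, are then joined.

Labels: labdane atom numbers are used (ring B = C5–C10; C20 = methyl on C10; C1–C2 = acetate arm on C10; C4/C3 = 2-methylpropanoate arm on C5; C17 = methyl on C8; side chain C11–C16). TMSE = 2-(trimethylsilyl)ethyl. Target configuration read from the SMILES: 5S,8S,9S,10R,13R in both halves and 14′R.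

Assumption: a telescoped one-pot operation counts as one step, and 2-(trimethylsilyl)ethanol, Me3SiCl and MeI are treated as reagents, not starting materials.

**Route**

Step 1
Reactants: 1 bromoacetyl bromide
Product: 2 2-(trimethylsilyl)ethyl bromoacetate
Conditions: 2-(trimethylsilyl)ethanol, pyridine, CH2Cl2, 0 °C
Reagents that add atoms: 2-(trimethylsilyl)ethanol, C[Si](C)(C)CCO
Why: alcoholysis of the acyl bromide (acyl substitution) is much faster than displacement of the alkyl bromide at 0 °C.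

Step 2
Reactants: 3 but-2-yn-1-ol
Product: 4 (Z)-3-iodobut-2-en-1-ol
Conditions: NaAlH2(OCH2CH2OMe)2, THF, 0 → 23 °C; then I2, −78 → 0 °C
Reagents that add atoms: iodine, II
Why: hydroxyl-directed trans-hydroalumination puts aluminium on C3 cis to the CH2O group, and iodinolysis with retention gives only the Z vinyl iodide.

Step 3
Reactants: 5 methyl 2-methylpropanoate
Product: 6 1-methoxy-2-methyl-1-(trimethylsilyloxy)prop-1-ene
Conditions: LiN(iPr)2, THF, −78 °C; then Me3SiCl, −78 → 23 °C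
Reagents that add atoms: chlorotrimethylsilane, C[Si](C)(C)Cl
Why: O-silylation of the lithium ester enolate gives the silyl ketene acetal, which has no geometry issue because the enolate carbon carries two methyls.

Step 4
Reactants: 7 2-methylcyclohex-2-en-1-one; 6 silyl ketene acetal; 2 TMSE bromoacetate
Product: 9 2-(trimethylsilyl)ethyl 2-[(1R,6S)-6-(1-methoxy-2-methyl-1-oxopropan-2-yl)-1-methyl-2-oxocyclohexyl]acetate, via silyl enol ether 8 (not isolated)
Conditions: 1-(2-methylphenyl)-3,3-diphenyltetrahydro-1H,3H-pyrrolo[1,2-c][1,3,2]oxazaborole·HNTf2 (20 mol %, used as whichever enantiomer gives Si-face attack at C3 of 7), Ph3PO (25 mol %), toluene, −20 °C; evaporate; then (Me2N)3S+ Me3SiF2− (1.1 equiv), THF, −78 °C; then 2, −78 → −30 °C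
Reagents that add atoms: none
Why: the oxazaborolidinium-catalysed enantioselective Mukaiyama–Michael addition sets C5 (S) by Si-face attack and gives a regiodefined silyl enol ether, whose fluoride-generated enolate is alkylated anti to the bulky C5 arm (fluoride-mediated regiospecific enolate alkylation), setting quaternary C10 (R).

Step 5
Reactants: 9 left keto diester
Product: 10 2-(trimethylsilyl)ethyl 2-[(1R,3RS,6S)-6-(1-methoxy-2-methyl-1-oxopropan-2-yl)-1,3-dimethyl-2-oxocyclohexyl]acetate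
Conditions: LiN(iPr)2 (1.05 equiv), THF, −78 °C; then MeI, −78 → −40 °C
Reagents that add atoms: iodomethane, CI
Why: kinetic enolate methylation can only occur at C8 because C10 is quaternary, and the new C8 centre is erased in the next step.

Step 6
Reactants: 10 left methyl ketone
Product: 11 2-(trimethylsilyl)ethyl 2-[(1R,6S)-6-(1-methoxy-2-methyl-1-oxopropan-2-yl)-1,3-dimethyl-2-(trifluoromethanesulfonyloxy)cyclohex-2-en-1-yl]acetate
Conditions: KN(SiMe3)2, THF, −78 → 0 °C; then PhNTf2, −78 → 23 °C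
Reagents that add atoms: N-phenylbis(trifluoromethanesulfonimide), O=S(=O)(N(c1ccccc1)S(=O)(=O)C(F)(F)F)C(F)(F)F
Why: O-triflation of the only possible ketone enolate (towards C8) gives the tetrasubstituted enol triflate.

Step 7
Reactants: 11 left enol triflate; 12 potassium vinyltrifluoroborate
Product: 13 2-(trimethylsilyl)ethyl 2-[(1R,6S)-2-ethenyl-6-(1-methoxy-2-methyl-1-oxopropan-2-yl)-1,3-dimethylcyclohex-2-en-1-yl]acetate
Conditions: PdCl2(dppf) (5 mol %), Et3N, n-PrOH, 90 °C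
Reagents that add atoms: none
Why: Suzuki–Miyaura vinylation of the enol triflate (oxidative addition of zerovalent palladium, vinyl transmetalation, reductive elimination) gives the 9-vinyl diene.

Step 8
Reactants: 13 left diene; 4 (Z)-3-iodobut-2-en-1-ol
Product: 16 2-(trimethylsilyl)ethyl 2-[(1R,2S,3S,6S)-3-hydroxy-2-[(3Z)-5-hydroxy-3-methylpent-3-en-1-yl]-6-(1-methoxy-2-methyl-1-oxopropan-2-yl)-1,3-dimethylcyclohexyl]acetate, via thexylborolane 14 (not isolated), via borinic acid 15 (not isolated)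
Conditions: ThxBH2 (1.1 equiv, from BH3·THF and 2,3-dimethylbut-2-ene), THF, −20 → 23 °C; then 4, PdCl2(dppf) (5 mol %), AsPh3 (10 mol %), aq Cs2CO3, DMF, 23 → 45 °C; then NaBO3·4H2O, THF/H2O, 23 °C
Reagents that add atoms: sodium perborate, O=BO[O-].[Na+]
Why: Proposed new method: thexylborane adds to the unhindered vinyl group (boron on C12) and the resulting R(Thx)BH hydroborates the tetrasubstituted C8=C9 bond intramolecularly through a five-membered borolane on the face anti to the axial C10 methyl, so syn delivery places H on C9 and B on C8 (sets C9 S and C8 S); after hydroxide activation only the primary C12–B bond can transmetalate to the alkenylpalladium iodide formed by oxidative addition of zerovalent palladium into 4, reductive elimination forms the C12–C13 bond with retention of the Z geometry, and the surviving tertiary C8–B bond is oxidised with retention to the C8 hydroxyl; the closest known reactions are the 9-BBN B-alkyl Suzuki–Miyaura coupling, thexylborane cyclic hydroboration of 1,3-dienes, and diboration/primary-selective coupling/oxidation sequences.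

Step 9
Reactants: 16 left allylic alcohol
Product: 18 2-(trimethylsilyl)ethyl 2-[(2R,4aS,5R,6S,8aS)-2-[(1R)-1,2-dihydroxyethyl]-6-(1-methoxy-2-methyl-1-oxopropan-2-yl)-2,5,8a-trimethyloctahydro-2H-chromen-5-yl]acetate, via epoxy alcohol 17 (not isolated)
Conditions: Ti(OiPr)4 (10 mol %), D-(−)-diisopropyl tartrate (12 mol %), t-BuOOH (2 equiv), 4 Å MS, CH2Cl2, −20 °C; then camphorsulfonic acid (10 mol %), 0 → 23 °C
Reagents that add atoms: tert-butyl hydroperoxide, CC(C)(C)OO
Why: reagent-controlled Sharpless asymmetric epoxidation of the (Z)-allylic alcohol gives the (13S,14R)-epoxide, which the tertiary C8 hydroxyl opens under acid 6-exo at the tertiary C13 with inversion, closing ring C and setting C13 (R) while C14 (R) keeps the epoxide oxygen.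

Step 10
Reactants: 18 left diol
Product: 19 2-(trimethylsilyl)ethyl 2-[(2R,4aS,5R,6S,8aS)-6-(1-methoxy-2-methyl-1-oxopropan-2-yl)-2,5,8a-trimethyl-2-[(4R)-2-sulfanylidene-1,3-dioxolan-4-yl]octahydro-2H-chromen-5-yl]acetate
Conditions: 1,1'-thiocarbonyldiimidazole (1.5 equiv), DMAP (10 mol %), toluene, 80 °C
Reagents that add atoms: 1,1'-thiocarbonyldiimidazole, S=C(n1ccnc1)n1ccnc1
Why: the only 1,2-diol is converted into its cyclic thionocarbonate (first stage of the Corey–Winter olefination) with no change at any stereocentre.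

Step 11
Reactants: 19 left thionocarbonate
Product: 20 2-(trimethylsilyl)ethyl 2-[(2R,4aS,5R,6S,8aS)-2-ethenyl-6-(1-methoxy-2-methyl-1-oxopropan-2-yl)-2,5,8a-trimethyloctahydro-2H-chromen-5-yl]acetate
Conditions: 1,3-dimethyl-2-phenyl-1,3,2-diazaphospholidine (3 equiv), THF, 40 °C
Reagents that add atoms: none
Why: Corey–Winter olefination in its mild Corey–Hopkins form removes sulfur and CO2 to give the terminal vinyl group, leaving quaternary C13 (R) and the acid-sensitive tertiary allylic ether untouched.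

Step 12
Reactants: 20 left vinyl diester
Product: 21 2-[(2R,4aS,5R,6S,8aS)-2-ethenyl-2,5,8a-trimethyl-5-{2-oxo-2-[2-(trimethylsilyl)ethoxy]ethyl}octahydro-2H-chromen-6-yl]-2-methylpropanoic acid
Conditions: NaSEt (4 equiv), DMF, 80 °C; then aq HCl to pH 3
Reagents that add atoms: none
Why: thiolate SN2 attack at the O-methyl carbon cleaves even this hindered methyl ester, while the TMSE ester (slower SN2 at a substituted carbon, no fluoride present) survives.

Step 13
Reactants: 22 2-methylpropanoyl chloride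
Product: 23 2-(trimethylsilyl)ethyl 2-methylpropanoate
Conditions: 2-(trimethylsilyl)ethanol, pyridine, CH2Cl2, 0 → 23 °C
Reagents that add atoms: 2-(trimethylsilyl)ethanol, C[Si](C)(C)CCO
Why: simple acyl chloride esterification.

Step 14
Reactants: 23 TMSE 2-methylpropanoate
Product: 24 2-methyl-1-[2-(trimethylsilyl)ethoxy]-1-(trimethylsilyloxy)prop-1-ene
Conditions: LiN(iPr)2, THF, −78 °C; then Me3SiCl, −78 → 23 °C
Reagents that add atoms: chlorotrimethylsilane, C[Si](C)(C)Cl
Why: O-silylation of the ester enolate as in step 3.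

Step 15
Reactants: 7 2-methylcyclohex-2-en-1-one; 24 silyl ketene acetal; 2 TMSE bromoacetate
Product: 26 2-(trimethylsilyl)ethyl 2-methyl-2-[(1S,2R)-2-methyl-3-oxo-2-{2-oxo-2-[2-(trimethylsilyl)ethoxy]ethyl}cyclohexyl]propanoate, via silyl enol ether 25 (not isolated)
Conditions: same oxazaborolidine·HNTf2 catalyst as in step 4 (20 mol %), Ph3PO (25 mol %), toluene, −20 °C; evaporate; then (Me2N)3S+ Me3SiF2− (1.0 equiv), THF, −78 °C; then 2, −78 → −30 °C
Reagents that add atoms: none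
Why: same enantioselective Mukaiyama–Michael addition (C5 S) and anti enolate alkylation (C10 R) as step 4; the one equivalent of fluoride is consumed by the far more fluorophilic O–SiMe3 group, so the C-silyl TMSE ester survives.

Step 16
Reactants: 26 right keto diester
Product: 27 2-(trimethylsilyl)ethyl 2-[(1S,2R,4RS)-2,4-dimethyl-3-oxo-2-{2-oxo-2-[2-(trimethylsilyl)ethoxy]ethyl}cyclohexyl]-2-methylpropanoate
Conditions: LiN(iPr)2 (1.05 equiv), THF, −78 °C; then MeI, −78 → −40 °C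
Reagents that add atoms: iodomethane, CI
Why: kinetic enolate methylation at C8, the only enolisable ketone position.

Step 17
Reactants: 27 right methyl ketone
Product: 28 2-(trimethylsilyl)ethyl 2-[(1S,2R)-2,4-dimethyl-2-{2-oxo-2-[2-(trimethylsilyl)ethoxy]ethyl}-3-(trifluoromethanesulfonyloxy)cyclohex-3-en-1-yl]-2-methylpropanoate
Conditions: KN(SiMe3)2, THF, −78 → 0 °C; then PhNTf2, −78 → 23 °C
Reagents that add atoms: N-phenylbis(trifluoromethanesulfonimide), O=S(=O)(N(c1ccccc1)S(=O)(=O)C(F)(F)F)C(F)(F)F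
Why: enol triflate formation as in step 6.

Step 18
Reactants: 28 right enol triflate; 12 potassium vinyltrifluoroborate
Product: 29 2-(trimethylsilyl)ethyl 2-[(1S,2R)-3-ethenyl-2,4-dimethyl-2-{2-oxo-2-[2-(trimethylsilyl)ethoxy]ethyl}cyclohex-3-en-1-yl]-2-methylpropanoate
Conditions: PdCl2(dppf) (5 mol %), Et3N, n-PrOH, 90 °C
Reagents that add atoms: none
Why: Suzuki–Miyaura vinylation as in step 7.

Step 19
Reactants: 29 right diene; 4 (Z)-3-iodobut-2-en-1-ol
Product: 32 2-(trimethylsilyl)ethyl 2-[(1S,2R,3S,4S)-4-hydroxy-3-[(3Z)-5-hydroxy-3-methylpent-3-en-1-yl]-2,4-dimethyl-2-{2-oxo-2-[2-(trimethylsilyl)ethoxy]ethyl}cyclohexyl]-2-methylpropanoate, via thexylborolane 30 (not isolated), via borinic acid 31 (not isolated)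
Conditions: ThxBH2 (1.1 equiv, from BH3·THF and 2,3-dimethylbut-2-ene), THF, −20 → 23 °C; then 4, PdCl2(dppf) (5 mol %), AsPh3 (10 mol %), aq Cs2CO3, DMF, 23 → 45 °C; then NaBO3·4H2O, THF/H2O, 23 °C
Reagents that add atoms: sodium perborate, O=BO[O-].[Na+]
Why: Proposed new method: the same cyclic hydroboration/primary-selective B-alkyl coupling/oxidation relay as in step 8 (intramolecular syn hydroboration anti to the C10 methyl sets C9 S and C8 S, only the primary C12–B bond transmetalates to the alkenylpalladium species from 4, and the tertiary C8–B bond is oxidised with retention); the closest known reactions are the 9-BBN B-alkyl Suzuki–Miyaura coupling and thexylborane cyclic hydroboration of 1,3-dienes.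

Step 20
Reactants: 32 right allylic alcohol
Product: 34 2-(trimethylsilyl)ethyl 2-[(2R,4aS,5R,6S,8aS)-2-[(1R)-1,2-dihydroxyethyl]-2,5,8a-trimethyl-5-{2-oxo-2-[2-(trimethylsilyl)ethoxy]ethyl}octahydro-2H-chromen-6-yl]-2-methylpropanoate, via epoxy alcohol 33 (not isolated)
Conditions: Ti(OiPr)4 (10 mol %), D-(−)-diisopropyl tartrate (12 mol %), t-BuOOH (2 equiv), 4 Å MS, CH2Cl2, −20 °C; then camphorsulfonic acid (10 mol %), 0 → 23 °C
Reagents that add atoms: tert-butyl hydroperoxide, CC(C)(C)OO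
Why: Sharpless asymmetric epoxidation and acid-triggered 6-exo epoxide opening with inversion as in step 9 set C14′ (R) and C13′ (R) and close ring C.

Step 21
Reactants: 21 left acid; 34 right diol
Product: 36 tris-TMSE ester of excoecarin R1 (TMSE esters at C2 and C2′ and C3′ with the C3–O–C15′ ester link and free 14′-OH), via acid chloride 35 (not isolated)
Conditions: 1-chloro-N,N,2-trimethylprop-1-en-1-amine (1.2 equiv), CH2Cl2, 0 → 23 °C; then 34 (1.0 equiv), DMAP (2 equiv), Et3N, CH2Cl2, 0 → 40 °C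
Reagents that add atoms: none
Why: the hindered acid is converted under neutral conditions into its acid chloride, and DMAP-catalysed acyl substitution then occurs only at the primary C15′ hydroxyl because the secondary C14′ hydroxyl next to quaternary C13′ is too hindered.

Step 22
Reactants: 36 protected dimer
Product: 37 excoecarin R1
Conditions: Bu4NF (6 equiv), THF, 0 → 23 °C; then pH 3 aqueous work-up
Reagents that add atoms: none
Why: fluoride attack at silicon fragments all three TMSE esters (β-elimination of ethene) whatever the acyl hindrance, while the hindered inter-unit ester, the vinyl group and both tertiary ethers are inert.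

**Compound list**

1 | bromoacetyl bromide | BrCC(Br)=O | starting material
2 | 2-(trimethylsilyl)ethyl bromoacetate | BrCC(=O)OCC[Si](C)(C)C | intermediate
3 | but-2-yn-1-ol | CC#CCO | starting material
4 | (Z)-3-iodobut-2-en-1-ol | OC/C=C(C)\I | intermediate
5 | methyl 2-methylpropanoate | CC(C)C(=O)OC | starting material
6 | 1-methoxy-2-methyl-1-(trimethylsilyloxy)prop-1-ene | COC(O[Si](C)(C)C)=C(C)C | intermediate
7 | 2-methylcyclohex-2-en-1-one | CC1=CCCCC1=O | starting material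
8 | methyl 2-methyl-2-[(1S)-2-methyl-3-(trimethylsilyloxy)cyclohex-2-en-1-yl]propanoate | CC1=C(O[Si](C)(C)C)CCC[C@@H]1C(C)(C)C(=O)OC | intermediate
9 | 2-(trimethylsilyl)ethyl 2-[(1R,6S)-6-(1-methoxy-2-methyl-1-oxopropan-2-yl)-1-methyl-2-oxocyclohexyl]acetate | O=C1[C@](C)(CC(=O)OCC[Si](C)(C)C)[C@@H](C(C)(C)C(=O)OC)CCC1 | intermediate
10 | 2-(trimethylsilyl)ethyl 2-[(1R,3RS,6S)-6-(1-methoxy-2-methyl-1-oxopropan-2-yl)-1,3-dimethyl-2-oxocyclohexyl]acetate (C8 epimers) | O=C1[C@](C)(CC(=O)OCC[Si](C)(C)C)[C@@H](C(C)(C)C(=O)OC)CCC1C | intermediate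
11 | 2-(trimethylsilyl)ethyl 2-[(1R,6S)-6-(1-methoxy-2-methyl-1-oxopropan-2-yl)-1,3-dimethyl-2-(trifluoromethanesulfonyloxy)cyclohex-2-en-1-yl]acetate | CC1=C(OS(=O)(=O)C(F)(F)F)[C@](C)(CC(=O)OCC[Si](C)(C)C)[C@@H](C(C)(C)C(=O)OC)CC1 | intermediate
12 | potassium vinyltrifluoroborate | C=C[B-](F)(F)F.[K+] | starting material
13 | 2-(trimethylsilyl)ethyl 2-[(1R,6S)-2-ethenyl-6-(1-methoxy-2-methyl-1-oxopropan-2-yl)-1,3-dimethylcyclohex-2-en-1-yl]acetate | CC1=C(C=C)[C@](C)(CC(=O)OCC[Si](C)(C)C)[C@@H](C(C)(C)C(=O)OC)CC1 | intermediate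
14 | B-thexyl borolane spanning C12 and C8 of the left series (boron on the C8 face that later bears OH, H on C9 syn to it) | CC(C)C(C)(C)B1CC[C@H]2[C@](C)(CC(=O)OCC[Si](C)(C)C)[C@@H](C(C)(C)C(=O)OC)CC[C@]12C | intermediate
15 | C8 thexylborinic acid of 16 (B(OH)Thx in place of the C8 hydroxyl) | OC/C=C(C)\CC[C@H]1[C@](C)(CC(=O)OCC[Si](C)(C)C)[C@@H](C(C)(C)C(=O)OC)CC[C@]1(C)B(O)C(C)(C)C(C)C | intermediate
16 | 2-(trimethylsilyl)ethyl 2-[(1R,2S,3S,6S)-3-hydroxy-2-[(3Z)-5-hydroxy-3-methylpent-3-en-1-yl]-6-(1-methoxy-2-methyl-1-oxopropan-2-yl)-1,3-dimethylcyclohexyl]acetate | OC/C=C(C)\CC[C@H]1[C@](C)(CC(=O)OCC[Si](C)(C)C)[C@@H](C(C)(C)C(=O)OC)CC[C@]1(C)O | intermediate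
17 | 2-(trimethylsilyl)ethyl 2-[(1R,2S,3S,6S)-3-hydroxy-2-{2-[(2S,3R)-3-(hydroxymethyl)-2-methyloxiran-2-yl]ethyl}-6-(1-methoxy-2-methyl-1-oxopropan-2-yl)-1,3-dimethylcyclohexyl]acetate | OC[C@H]1O[C@@]1(C)CC[C@H]2[C@](C)(CC(=O)OCC[Si](C)(C)C)[C@@H](C(C)(C)C(=O)OC)CC[C@]2(C)O | intermediate
18 | 2-(trimethylsilyl)ethyl 2-[(2R,4aS,5R,6S,8aS)-2-[(1R)-1,2-dihydroxyethyl]-6-(1-methoxy-2-methyl-1-oxopropan-2-yl)-2,5,8a-trimethyloctahydro-2H-chromen-5-yl]acetate | OC[C@@H](O)[C@@]1(C)CC[C@H]2[C@](C)(CC(=O)OCC[Si](C)(C)C)[C@@H](C(C)(C)C(=O)OC)CC[C@]2(C)O1 | intermediate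
19 | 2-(trimethylsilyl)ethyl 2-[(2R,4aS,5R,6S,8aS)-6-(1-methoxy-2-methyl-1-oxopropan-2-yl)-2,5,8a-trimethyl-2-[(4R)-2-sulfanylidene-1,3-dioxolan-4-yl]octahydro-2H-chromen-5-yl]acetate | S=C1OC[C@@H](O1)[C@@]2(C)CC[C@H]3[C@](C)(CC(=O)OCC[Si](C)(C)C)[C@@H](C(C)(C)C(=O)OC)CC[C@]3(C)O2 | intermediate
20 | 2-(trimethylsilyl)ethyl 2-[(2R,4aS,5R,6S,8aS)-2-ethenyl-6-(1-methoxy-2-methyl-1-oxopropan-2-yl)-2,5,8a-trimethyloctahydro-2H-chromen-5-yl]acetate | C=C[C@@]1(C)CC[C@H]2[C@](C)(CC(=O)OCC[Si](C)(C)C)[C@@H](C(C)(C)C(=O)OC)CC[C@]2(C)O1 | intermediate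
21 | 2-[(2R,4aS,5R,6S,8aS)-2-ethenyl-2,5,8a-trimethyl-5-{2-oxo-2-[2-(trimethylsilyl)ethoxy]ethyl}octahydro-2H-chromen-6-yl]-2-methylpropanoic acid | C=C[C@@]1(C)CC[C@H]2[C@](C)(CC(=O)OCC[Si](C)(C)C)[C@@H](C(C)(C)C(O)=O)CC[C@]2(C)O1 | intermediate
22 | 2-methylpropanoyl chloride | CC(C)C(Cl)=O | starting material
23 | 2-(trimethylsilyl)ethyl 2-methylpropanoate | CC(C)C(=O)OCC[Si](C)(C)C | intermediate
24 | 2-methyl-1-[2-(trimethylsilyl)ethoxy]-1-(trimethylsilyloxy)prop-1-ene | CC(C)=C(OCC[Si](C)(C)C)O[Si](C)(C)C | intermediate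
25 | 2-(trimethylsilyl)ethyl 2-methyl-2-[(1S)-2-methyl-3-(trimethylsilyloxy)cyclohex-2-en-1-yl]propanoate | CC1=C(O[Si](C)(C)C)CCC[C@@H]1C(C)(C)C(=O)OCC[Si](C)(C)C | intermediate
26 | 2-(trimethylsilyl)ethyl 2-methyl-2-[(1S,2R)-2-methyl-3-oxo-2-{2-oxo-2-[2-(trimethylsilyl)ethoxy]ethyl}cyclohexyl]propanoate | O=C1[C@](C)(CC(=O)OCC[Si](C)(C)C)[C@@H](C(C)(C)C(=O)OCC[Si](C)(C)C)CCC1 | intermediate
27 | 2-(trimethylsilyl)ethyl 2-[(1S,2R,4RS)-2,4-dimethyl-3-oxo-2-{2-oxo-2-[2-(trimethylsilyl)ethoxy]ethyl}cyclohexyl]-2-methylpropanoate (C8 epimers) | O=C1[C@](C)(CC(=O)OCC[Si](C)(C)C)[C@@H](C(C)(C)C(=O)OCC[Si](C)(C)C)CCC1C | intermediate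
28 | 2-(trimethylsilyl)ethyl 2-[(1S,2R)-2,4-dimethyl-2-{2-oxo-2-[2-(trimethylsilyl)ethoxy]ethyl}-3-(trifluoromethanesulfonyloxy)cyclohex-3-en-1-yl]-2-methylpropanoate | CC1=C(OS(=O)(=O)C(F)(F)F)[C@](C)(CC(=O)OCC[Si](C)(C)C)[C@@H](C(C)(C)C(=O)OCC[Si](C)(C)C)CC1 | intermediate
29 | 2-(trimethylsilyl)ethyl 2-[(1S,2R)-3-ethenyl-2,4-dimethyl-2-{2-oxo-2-[2-(trimethylsilyl)ethoxy]ethyl}cyclohex-3-en-1-yl]-2-methylpropanoate | CC1=C(C=C)[C@](C)(CC(=O)OCC[Si](C)(C)C)[C@@H](C(C)(C)C(=O)OCC[Si](C)(C)C)CC1 | intermediate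
30 | B-thexyl borolane spanning C12 and C8 of the right series | CC(C)C(C)(C)B1CC[C@H]2[C@](C)(CC(=O)OCC[Si](C)(C)C)[C@@H](C(C)(C)C(=O)OCC[Si](C)(C)C)CC[C@]12C | intermediate
31 | C8 thexylborinic acid of 32 | OC/C=C(C)\CC[C@H]1[C@](C)(CC(=O)OCC[Si](C)(C)C)[C@@H](C(C)(C)C(=O)OCC[Si](C)(C)C)CC[C@]1(C)B(O)C(C)(C)C(C)C | intermediate
32 | 2-(trimethylsilyl)ethyl 2-[(1S,2R,3S,4S)-4-hydroxy-3-[(3Z)-5-hydroxy-3-methylpent-3-en-1-yl]-2,4-dimethyl-2-{2-oxo-2-[2-(trimethylsilyl)ethoxy]ethyl}cyclohexyl]-2-methylpropanoate | OC/C=C(C)\CC[C@H]1[C@](C)(CC(=O)OCC[Si](C)(C)C)[C@@H](C(C)(C)C(=O)OCC[Si](C)(C)C)CC[C@]1(C)O | intermediate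
33 | (13S,14R)-13,14-epoxide of 32 (2-{2-[(2S,3R)-3-(hydroxymethyl)-2-methyloxiran-2-yl]ethyl} side chain) | OC[C@H]1O[C@@]1(C)CC[C@H]2[C@](C)(CC(=O)OCC[Si](C)(C)C)[C@@H](C(C)(C)C(=O)OCC[Si](C)(C)C)CC[C@]2(C)O | intermediate
34 | 2-(trimethylsilyl)ethyl 2-[(2R,4aS,5R,6S,8aS)-2-[(1R)-1,2-dihydroxyethyl]-2,5,8a-trimethyl-5-{2-oxo-2-[2-(trimethylsilyl)ethoxy]ethyl}octahydro-2H-chromen-6-yl]-2-methylpropanoate | OC[C@@H](O)[C@@]1(C)CC[C@H]2[C@](C)(CC(=O)OCC[Si](C)(C)C)[C@@H](C(C)(C)C(=O)OCC[Si](C)(C)C)CC[C@]2(C)O1 | intermediate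
35 | acid chloride of 21 (C3 carbonyl chloride) | C=C[C@@]1(C)CC[C@H]2[C@](C)(CC(=O)OCC[Si](C)(C)C)[C@@H](C(C)(C)C(Cl)=O)CC[C@]2(C)O1 | intermediate
36 | tris-TMSE ester of excoecarin R1 (TMSE esters at C2, C2′ and C3′; C3–O–C15′ ester; free 14′-OH) | C=C[C@@]1(C)CC[C@H]2[C@](C)(CC(=O)OCC[Si](C)(C)C)[C@@H](C(C)(C)C(=O)OC[C@@H](O)[C@@]3(C)CC[C@H]4[C@](C)(CC(=O)OCC[Si](C)(C)C)[C@@H](C(C)(C)C(=O)OCC[Si](C)(C)C)CC[C@]4(C)O3)CC[C@]2(C)O1 | intermediate
37 | excoecarin R1 | C=C[C@@]1(C)CC[C@H]2[C@](C)(CC(=O)O)[C@@H](C(C)(C)C(=O)OC[C@@H](O)[C@@]3(C)CC[C@H]4[C@](C)(CC(=O)O)[C@@H](C(C)(C)C(=O)O)CC[C@]4(C)O3)CC[C@]2(C)O1 | target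

**Step count and risks**

Total step count: 22. Longest linear sequence: 12 steps (steps 3 to 12, then 21 and 22).

Steps most likely to fail:

Step 8 (the new relay, left series). The weak points are transmetalation from the hindered B-thexyl borolane and the face selectivity of the intramolecular hydroboration. The fallback sets out from diene 13 and comes back at 16. The same thexylborane cyclic hydroboration gives 14, but boron is then used without palladium: ICl/NaOAc in MeOH at 0 °C cleaves only the primary C12–B bond to the iodide (known iodinolysis of organoboranes) and NaBO3 oxidises the tertiary C8–B bond, giving the left 12-iodo-8-ol F1. A known nickel-catalysed reductive cross-electrophile coupling of F1 with vinyl iodide 4 (NiI2, 4,4′-di-tert-butyl-2,2′-bipyridine, Zn, DMA, 23 °C), which tolerates free hydroxyls and keeps the Z geometry, then gives 16.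

Step 19 (the same new relay, right series). The fallback sets out from diene 29 and comes back at 32 by the same known sequence: thexylborane cyclic hydroboration to 30, ICl/NaOAc iodinolysis and NaBO3 oxidation to the right 12-iodo-8-ol F2, then nickel-catalysed reductive coupling of F2 with 4.

Step 21 (acylation of a β-branched primary alcohol by a very hindered acid chloride). The fallback sets out from diol 34 (together with acid 21) and comes back at 36 by reversing the polarity. Diol 34 is tosylated selectively at the primary hydroxyl (TsCl, Et3N, cat. Bu2SnO) to the primary tosylate F3 and closed with DBU in CH2Cl2 to the terminal (14R)-epoxide F4. The caesium carboxylate of 21 (Cs2CO3, DMF, 70 °C) opens F4 at the primary C15′ by SN2 O-alkylation, giving 36 with the 14′-hydroxyl already free and no substitution at the hindered carbonyl.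

**Further compounds**

F1 | step 8 | 2-(trimethylsilyl)ethyl 2-[(1R,2S,3S,6S)-3-hydroxy-2-(2-iodoethyl)-6-(1-methoxy-2-methyl-1-oxopropan-2-yl)-1,3-dimethylcyclohexyl]acetate | ICC[C@H]1[C@](C)(CC(=O)OCC[Si](C)(C)C)[C@@H](C(C)(C)C(=O)OC)CC[C@]1(C)O
F2 | step 19 | 2-(trimethylsilyl)ethyl 2-[(1S,2R,3S,4S)-4-hydroxy-3-(2-iodoethyl)-2,4-dimethyl-2-{2-oxo-2-[2-(trimethylsilyl)ethoxy]ethyl}cyclohexyl]-2-methylpropanoate | ICC[C@H]1[C@](C)(CC(=O)OCC[Si](C)(C)C)[C@@H](C(C)(C)C(=O)OCC[Si](C)(C)C)CC[C@]1(C)O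
F3 | step 21 | primary (C15′) 4-methylbenzenesulfonate of diol 34 | Cc1ccc(cc1)S(=O)(=O)OC[C@@H](O)[C@@]1(C)CC[C@H]2[C@](C)(CC(=O)OCC[Si](C)(C)C)[C@@H](C(C)(C)C(=O)OCC[Si](C)(C)C)CC[C@]2(C)O1
F4 | step 21 | (14′R)-14′,15′-epoxide derived from diol 34 | C1O[C@H]1[C@@]2(C)CC[C@H]3[C@](C)(CC(=O)OCC[Si](C)(C)C)[C@@H](C(C)(C)C(=O)OCC[Si](C)(C)C)CC[C@]3(C)O2
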